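**Plan**

- Ring numbering: C1 (CO2H), C2 (OH), C3 (H), C4 (OH), C5 (CH3), C6 (13-methyltetradecyl, chain carbons C1'–C14'). The meta-dioxygenated edge C2(O)–C3(H)–C4(O) of the single benzene ring is the sum of a ketene carbonyl carbon (C4) and the two carbons of an alkoxyacetylene (C3, C2). The other edge, C1–C6–C5, is a vinylketene skeleton that carries the carboxyl group on its ketene carbon, and this is what allows a one-flask benzannulation.
- Retrosynthesis: C1–C2, C3–C4 and C4–C5 are cut to release ethoxyacetylene and the carboxyl-substituted vinylketene. Its C1–C6 bond is traced back by a Wolff disconnection to an acyclic α-diazo-β-keto ester with a γ,δ-double bond. C5–C6 is then cut as an aldol, C6–C1' as a dianion alkylation and C11'–C12' as a copper-catalysed alkyl–alkyl coupling.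
- Forward: the branched chain is made first (steps 1–2) and joined to tert-butyl acetoacetate (step 3). The propenyl unit and the diazo group are added (steps 4–6), the benzene ring, the only ring, arises in step 7, and one Lewis acid step unmasks the acid and the C2 phenol (step 8).
- Stereochemistry: the target has no stereocenter. The stereocenters made in step 4 and the E double bond set in step 6 are all consumed when the arene forms.

Key step: step 7

Remark: the carboxyl group is carried as a tert-butyl ester, not a methyl ester, because a 2,6-disubstituted electron-rich methyl benzoate resists hydrolysis while the free acid decarboxylates easily; the tert-butyl group leaves in the same Lewis acid step as the ethyl ether, is transparent at the irradiation wavelength and keeps 11 from lactonizing.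

**Route**

Step 1
Reactants: 1 11-bromoundecan-1-ol; 2 isobutylmagnesium bromide
Product: 4 13-methyltetradecan-1-ol, via bromomagnesium alkoxide 3 (not isolated)
Conditions: 2 (2.5 equiv), Li2CuCl4 (3 mol %), THF, −10 °C → rt; aq NH4Cl
Reagents that add atoms: none
Why: Copper-catalysed alkyl–alkyl cross-coupling of a primary bromide with a primary Grignard reagent (Kochi coupling) should proceed cleanly, because the first equivalent of 2 only converts the hydroxyl group into the inert alkoxide 3 and the remaining reagent displaces bromide at the unhindered C11 terminus.

Step 2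
Reactants: 4 13-methyltetradecan-1-ol
Product: 5 1-bromo-13-methyltetradecane
Conditions: CBr4, PPh3, CH2Cl2, 0 °C → rt
Reagents that add atoms: carbon tetrabromide, BrC(Br)(Br)Br
Why: Appel bromination of an unhindered primary alcohol is an SN2 displacement of the phosphonium-activated oxygen by bromide under neutral conditions, with nothing else in the molecule to react.

Step 3
Reactants: 6 tert-butyl 3-oxobutanoate (tert-butyl acetoacetate); 5 1-bromo-13-methyltetradecane
Product: 8 tert-butyl 17-methyl-3-oxooctadecanoate, via acetoacetate dianion 7 (not isolated)
Conditions: NaH, THF, 0 °C; n-BuLi, 0 °C; 5, 0 °C → rt; 1 M HCl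
Reagents that add atoms: none
Why: In the β-keto ester dianion alkylation (Weiler alkylation) the terminal carbanion of 7 is far more nucleophilic than the stabilized central one, so the primary bromide 5 is attacked by SN2 at the methyl terminus only, and the tert-butyl ester resists attack by the bases.

Step 4
Reactants: 8 tert-butyl 17-methyl-3-oxooctadecanoate; 9 acetaldehyde
Product: 11 tert-butyl 5-hydroxy-4-(13-methyltetradecyl)-3-oxohexanoate (racemic syn/anti mixture), via keto ester dianion 10 (not isolated)
Conditions: LiN(iPr)2 (2.2 equiv), THF, −78 → 0 °C; 9 (3 equiv), −78 °C; AcOH, −78 °C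
Reagents that add atoms: none
Why: The dianion 10 reacts at its γ-carbon (C4) in an aldol addition to acetaldehyde at −78 °C and a cold acetic acid quench prevents retro-aldol cleavage; the two new stereocenters (C4, C5) arise without control as a diastereomer mixture, which is acceptable because both become sp2 carbons in step 6, and the tert-butyl ester keeps the δ-hydroxy ester from lactonizing.

Step 5
Reactants: 11 tert-butyl 5-hydroxy-4-(13-methyltetradecyl)-3-oxohexanoate
Product: 12 tert-butyl 2-diazo-5-hydroxy-4-(13-methyltetradecyl)-3-oxohexanoate (diastereomer mixture)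
Conditions: 4-AcNHC6H4SO2N3, Et3N, MeCN, 0 °C → rt
Reagents that add atoms: 4-acetamidobenzenesulfonyl azide, CC(=O)Nc1ccc(cc1)S(=O)(=O)N=[N+]=[N-]
Why: Regitz diazo transfer needs only the doubly activated C2 methylene and a tertiary amine, tolerates the free secondary alcohol, and by replacing both C2 hydrogens ensures that the base in step 6 can only deprotonate C4.

Step 6
Reactants: 12 tert-butyl 2-diazo-5-hydroxy-4-(13-methyltetradecyl)-3-oxohexanoate
Product: 14 tert-butyl (E)-2-diazo-4-(13-methyltetradecyl)-3-oxohex-4-enoate, via mesylate 13 (not isolated)
Conditions: MsCl (1.5 equiv), Et3N (3 equiv), CH2Cl2, 0 °C; DBU (2 equiv), 0 °C → rt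
Reagents that add atoms: none
Why: Mesylation of the secondary alcohol followed by DBU-induced E1cB elimination through the C4 enolate of the diazo ketone should give the conjugated enone, and because the enolate pathway is stereoconvergent for both diastereomers of 13 it leads to the more stable E isomer (methyl trans to the acyl group), while the base-stable diazo keto ester is untouched.

Step 7
Reactants: 14 tert-butyl (E)-2-diazo-4-(13-methyltetradecyl)-3-oxohex-4-enoate; 15 ethoxyethyne (ethoxyacetylene)
Product: 20 tert-butyl 2-ethoxy-4-hydroxy-5-methyl-6-(13-methyltetradecyl)benzoate, via vinylketene 16 (not isolated), via vinylcyclobutenone 17 (not isolated), via dienylketene 18 (not isolated), via cyclohexadienone 19 (not isolated)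
Conditions: 15 (5 equiv), degassed CH2Cl2 (0.05 M), hν (300 nm), rt; evaporate; PhMe, 80 °C
Reagents that add atoms: none
Why: Proposed new method: irradiation expels N2 from 14 with 1,2-shift of the alkenyl group from the ketone carbon to the diazo carbon (Wolff rearrangement, new C1–C6 bond) to give the carboxyl-substituted vinylketene 16, whose electrophilic carbonyl carbon (future C4) is attacked by the unsubstituted carbon of 15 while the ethoxy-bearing carbon bonds to the ester-bearing ketene carbon, so that a [2+2] cycloaddition forms C3–C4 and C1–C2 and closes the transient four-membered ring of 17. On warming, 17 undergoes reversible four-electron electrocyclic opening, and the dienylketene 18 that has the alkenyl group cis to the ketene closes the benzene ring by thermally allowed disrotatory six-electron electrocyclization (new C4–C5 bond) to dienone 19, which enolizes irreversibly to phenol 20. The closest known reaction type is the diazo ketone variant of the Danheiser benzannulation (Wolff rearrangement, ketene–alkoxyalkyne or ketene–silyloxyalkyne [2+2], 4π opening, 6π closure), established for vinylketenes with hydrogen or carbon substituents on the ketene carbon but not with an ester there. No stereocenter is created in 20; the quaternary carbon of 17 and the methine carbon of 19 are transient, and the E alkene of 14 merely places the C5 methyl group on the outside of the closing triene. The regiochemistry rests on the polarization of the ynol ether (nucleophilic terminal carbon to the ketene carbonyl carbon) and on the known preference of α-diazo-β-keto esters for migration of the carbon group over the alkoxy group. The selectivity the step still needs is carbon–carbon closure of the ketene–alkyne adduct rather than closure through the ester oxygen (hetero-[4+2] to a 4-pyranone), which the substrate only biases (bulky tert-butyl ester, excess 15 at room temperature so that the ketene is trapped as it forms) and does not guarantee.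

Step 8
Reactants: 20 tert-butyl 2-ethoxy-4-hydroxy-5-methyl-6-(13-methyltetradecyl)benzoate
Product: 21 2,4-dihydroxy-5-methyl-6-(13-methyltetradecyl)benzoic acid (CNP0092306.0)
Conditions: BBr3 (4 equiv), CH2Cl2, −78 → 0 °C; ice-water
Reagents that add atoms: none
Why: BBr3 acts as a Lewis acid dealkylating agent, ionizing the tert-butyl ester by alkyl–oxygen fission and cleaving the aryl ethyl ether by bromide attack on the boron-complexed ethoxy group (helped by chelation between the carboxyl and the ortho oxygen), and hydrolysis of the B–O bonds at 0 °C releases the acid and both phenols without the heat that makes such electron-rich salicylic acids lose CO2.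

**Compound list**

1 | 11-bromoundecan-1-ol | OCCCCCCCCCCCBr | starting material
2 | isobutylmagnesium bromide | CC(C)C[Mg]Br | starting material
3 | bromomagnesium 11-bromoundecan-1-olate | BrCCCCCCCCCCCO[Mg]Br | intermediate (not isolated)
4 | 13-methyltetradecan-1-ol | CC(C)CCCCCCCCCCCCO | intermediate
5 | 1-bromo-13-methyltetradecane | CC(C)CCCCCCCCCCCCBr | intermediate
6 | tert-butyl 3-oxobutanoate | CC(=O)CC(=O)OC(C)(C)C | starting material
7 | sodium lithium dianion of 6 (1-tert-butoxybuta-1,3-diene-1,3-diolate) | [Na+].[Li+].C=C([O-])C=C([O-])OC(C)(C)C | intermediate (not isolated)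
8 | tert-butyl 17-methyl-3-oxooctadecanoate | CC(C)CCCCCCCCCCCCCC(=O)CC(=O)OC(C)(C)C | intermediate
9 | acetaldehyde | CC=O | starting material
10 | dilithium dianion of 8 (1-tert-butoxy-17-methyloctadeca-1,3-diene-1,3-diolate) | [Li+].[Li+].CC(C)CCCCCCCCCCCCC=C([O-])C=C([O-])OC(C)(C)C | intermediate (not isolated)
11 | tert-butyl 5-hydroxy-4-(13-methyltetradecyl)-3-oxohexanoate (racemic, syn/anti mixture) | CC(O)C(CCCCCCCCCCCCC(C)C)C(=O)CC(=O)OC(C)(C)C | intermediate
12 | tert-butyl 2-diazo-5-hydroxy-4-(13-methyltetradecyl)-3-oxohexanoate (racemic, syn/anti mixture) | CC(O)C(CCCCCCCCCCCCC(C)C)C(=O)C(=[N+]=[N-])C(=O)OC(C)(C)C | intermediate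
13 | tert-butyl 2-diazo-5-(methanesulfonyloxy)-4-(13-methyltetradecyl)-3-oxohexanoate (diastereomer mixture) | CC(OS(C)(=O)=O)C(CCCCCCCCCCCCC(C)C)C(=O)C(=[N+]=[N-])C(=O)OC(C)(C)C | intermediate (not isolated)
14 | tert-butyl (E)-2-diazo-4-(13-methyltetradecyl)-3-oxohex-4-enoate | CC(C)(C)OC(=O)C(=[N+]=[N-])C(=O)/C(CCCCCCCCCCCCC(C)C)=C/C | intermediate (key-step precursor)
15 | ethoxyethyne (ethoxyacetylene) | C#COCC | starting material
16 | tert-butyl (3E)-3-(13-methyltetradecyl)-2-(oxomethylidene)pent-3-enoate (vinylketene) | CC(C)(C)OC(=O)C(=C=O)/C(CCCCCCCCCCCCC(C)C)=C/C | intermediate (not isolated)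
17 | tert-butyl 2-ethoxy-1-[(2E)-16-methylheptadec-2-en-3-yl]-4-oxocyclobut-2-ene-1-carboxylate (racemic) | CCOC1=CC(=O)C1(C(=O)OC(C)(C)C)/C(CCCCCCCCCCCCC(C)C)=C/C | intermediate (not isolated)
18 | tert-butyl (2Z)-3-ethoxy-2-[(2E)-16-methylheptadec-2-en-3-yl]-5-oxopenta-2,4-dienoate (dienylketene, alkenyl group cis to the ketene) | O=C=C/C(OCC)=C(\C(CCCCCCCCCCCCC(C)C)=C\C)C(=O)OC(C)(C)C | intermediate (not isolated)
19 | tert-butyl 6-ethoxy-3-methyl-2-(13-methyltetradecyl)-4-oxocyclohexa-1,5-diene-1-carboxylate (keto tautomer of 20, racemic) | CCOC1=CC(=O)C(C)C(CCCCCCCCCCCCC(C)C)=C1C(=O)OC(C)(C)C | intermediate (not isolated)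
20 | tert-butyl 2-ethoxy-4-hydroxy-5-methyl-6-(13-methyltetradecyl)benzoate | CCOc1cc(O)c(C)c(CCCCCCCCCCCCC(C)C)c1C(=O)OC(C)(C)C | intermediate (key-step product)
21 | 2,4-dihydroxy-5-methyl-6-(13-methyltetradecyl)benzoic acid | Cc1c(O)cc(O)c(C(=O)O)c1CCCCCCCCCCCCC(C)C | target

**Step count and risks**

Total step count: 8. Longest linear sequence: 8 steps (1 → 21); the route is fully linear.

Steps most likely to fail:

1. Step 7. The ketene–ynol ether adduct may close through the ester carbonyl oxygen (hetero-[4+2]) instead of through carbon. During ring opening of 17 the ester rather than the alkenyl group may also turn inward and then close through oxygen. The photogenerated carbene may be captured by the alkyne before it rearranges. The fallback builds the arene by the established Michael–Claisen/aromatization route to 2,4-dihydroxy-6-alkylbenzoates. It sets out from bromide 5: magnesium in THF should give (13-methyltetradecyl)magnesium bromide F1, which is formylated with DMF (Bouveault reaction, dilute HCl work-up) to 14-methylpentadecanal F2. Wittig olefination with 3-(triphenylphosphoranylidene)butan-2-one in hot toluene should give (E)-3,17-dimethyloctadec-3-en-2-one F3. Conjugate addition of dibenzyl malonate (NaH, THF, reflux) with Claisen ring closure in the same flask should give benzyl 2-hydroxy-5-methyl-6-(13-methyltetradecyl)-4-oxocyclohex-2-ene-1-carboxylate F4. Oxidative aromatization with Br2 in DMF should give benzyl 2,4-dihydroxy-5-methyl-6-(13-methyltetradecyl)benzoate F5, and hydrogenolysis (H2, Pd/C, EtOAc) comes back to the route at the target 21.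

2. Step 8. The electron-rich acid may undergo protodecarboxylation by the HBr formed during dealkylation, and the tert-butyl cation may alkylate C3. The fallback gives up the carboxyl group on purpose and puts it back. It sets out from 20: hot 48% HBr in AcOH should remove the ethyl and tert-butyl groups and decarboxylate to 4-methyl-5-(13-methyltetradecyl)benzene-1,3-diol F6. Chelation-directed carboxylation of this resorcinol with MeOMgOCO2Me (methyl magnesium carbonate) in DMF at 120 °C, then cold dilute HCl, comes back at 21. The magnesium phenoxide should direct CO2 to the carbon ortho to one hydroxyl and para to the other, and the acid is liberated only at 0 °C.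

3. Step 4. Proton transfer from enolizable acetaldehyde to the hindered secondary γ-carbanion, or retro-aldol cleavage of the aldolate before the quench, may erode the addition. The fallback inverts the order of aldol and diazo transfer and replaces the dianion by a titanium enolate. It sets out from 8: diazo transfer (4-AcNHC6H4SO2N3, Et3N, MeCN) should give tert-butyl 2-diazo-17-methyl-3-oxooctadecanoate F7. Its titanium enolate (TiCl4, Et3N, CH2Cl2, −78 °C) should add to acetaldehyde at C4 and so come back to the route at 12, before step 6.

Further compounds
F1 | step 7 | (13-methyltetradecyl)magnesium bromide | CC(C)CCCCCCCCCCCC[Mg]Br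
F2 | step 7 | 14-methylpentadecanal | CC(C)CCCCCCCCCCCCC=O
F3 | step 7 | (E)-3,17-dimethyloctadec-3-en-2-one | CC(=O)/C(C)=C/CCCCCCCCCCCCC(C)C
F4 | step 7 | benzyl 2-hydroxy-5-methyl-6-(13-methyltetradecyl)-4-oxocyclohex-2-ene-1-carboxylate | CC1C(=O)C=C(O)C(C(=O)OCc2ccccc2)C1CCCCCCCCCCCCC(C)C
F5 | step 7 | benzyl 2,4-dihydroxy-5-methyl-6-(13-methyltetradecyl)benzoate | Cc1c(O)cc(O)c(C(=O)OCc2ccccc2)c1CCCCCCCCCCCCC(C)C
F6 | step 8 | 4-methyl-5-(13-methyltetradecyl)benzene-1,3-diol | Cc1c(O)cc(O)cc1CCCCCCCCCCCCC(C)C
F7 | step 4 | tert-butyl 2-diazo-17-methyl-3-oxooctadecanoate | CC(C)CCCCCCCCCCCCCC(=O)C(=[N+]=[N-])C(=O)OC(C)(C)C
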